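At early times in the theta run J climbs and then flattens, 39.3 % at 0.833 min and 43.6 % at 3.00 min, with Q at 10.0 %. So I freeze it: the ceiling, the fraction of the charge that the solution holds as J while solid stands, is read as 43.6 %, give or take 1 percentage point, for this charge of D, and with the solubility held, a larger charge lowers it in proportion.

| flask | D | Z | remark | time |
|---|---|---|---|---|
| theta | 0.30 M | 0.18 M | run made earlier |  |
| flask | 0.30 M | 0.360 M |  | 30 min |

- theta (time / min: Q / %, J / %): 0.250: 0, 24.5; 0.417: 0, 32.0; 0.833: 1.3, 39.3; 1.50: 6.2, 42.4; 3.00: 10.0, 43.6

(each reading ± 1 percentage point)

- D is a solid; its amount is given per volume of the solution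
- at the start none of D is in solution
- J is what D becomes in solution
- J means what is dissolved; the solid is not counted in it

- Q at 30 min, in percent of the D charged
- concentration of J in solution at 15 min, in percent of saturation
- the change that raises the amount of Q at 30 min, in percent of the D charged most ("none" if none brings more than 2 percentage points) (Saturday's / Friday's / Thursday's / none)
- amount of Q at 30 min, in percent of the D charged, after Friday's

- Saturday's: doubling the dissolution coefficient of D, all else as stated
- Friday's: doubling the amount of Z, all else as stated
- Thursday's: doubling the solubility of D, all else as stated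

You take over a flask with twice the Z of the theta run. With J frozen, Q's gain is pseudo-first-order in Z. In the theta run Q gained 3.8 points in 1.50 min. Doubled, that gain draws on a solid store of 56.4 %, which by my estimate lasts about 11.1 min, less than 15 min, though falling Z stretches it. So I expect this flask at 15 min to hold no solid, with J under the ceiling. Leave the dissolution alone: J in the theta run was flat by 3.00 min, far shorter than 30 min.

The forecast gives 49 % for Q, 100 % of saturation for J, Friday's as best and 86 % after it, on this ground: “At 15 min J+Q is about 78%, so solid remains and J is still saturated (100%).” My reckoning parts from it on that solid.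

The flask gives 16.1 % of Q, J at 50.6 % of saturation, Friday's as best and 26.3 % after it.

    D ⇌ J, rate k1*(cs1 - [J]) while solid is left; crystals form when [J] > cs1 (solubility = 0.130 M, k = 3.40 min⁻¹)
    J + Z ⇌ Q (K = 6.20 M⁻¹, k = 0.760 M⁻¹ min⁻¹)
    J + Q → G (k = 0.650 M⁻¹ min⁻¹)

At 30.0 min in this flask, J passes into Q 4.9 times as fast, forward rate alone, as J and Q pass into G. Yet over the run the backward turnover of the Q step is 62 % of the forward one, and at the end this flask stands at Q 16.1 % and G 71.4 %, each G counted as two. At 15.0 min this flask reads D 0 % and J 21.9 %, which is 50.2 % of the ceiling. With 1.2 M of D the ceiling becomes 10.9 % of the charge, and that flask at 30.0 min reads D 52.8 % and J 10.6 %.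

The data were computed on assumed constants; scatter was added.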